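Labdane numbering is used for every intermediate: C1–C10 decalin, C11–C16 side chain, C17 on C8, C18/C19 on C4, C20 on C10. Compound numbers are those of the steps and the compound list below.

## The problem

Target 29 is an ent-labdane: a trans-fused decalin (ring A = C1–C5/C10 with the gem-dimethyl carbon C4, ring B = C5–C10) with a quaternary, methyl-bearing C10. Its skeletal stereocentres C5, C9 and C10 belong to the enantiomeric series, so the common normal-series labdane feedstocks cannot supply them. Ring B carries three contiguous oxygenated stereocentres, the C6 hydroxyl, the C7 acetate and the tertiary C8 hydroxyl, all equatorial, with the C17 methyl axial and syn to the C10 methyl. Once C5, C9 and C10 are fixed, the axial methyl groups on C10 and C4 close one face of ring B, so C6, C7 and C8 can be set by substrate control; nothing in ring B could set the quaternary C10 in return. The side chain ends in a trisubstituted 12Z,14-diene, the less stable geometry, which must come from a stereodefined bond formation and not from elimination or equilibration. The molecule is fragile in three ways: acid lets the C8 hydroxyl add to the protonated diene, base lets the C7 acetate move to the free C6 hydroxyl, and forcing acid eliminates the tertiary alcohol. What makes a short entry possible is that C1–C20 form an unbroken head-to-tail tetraprenyl chain. The C4–C5 and C9–C10 bonds are those of a proton-initiated chair–chair bicyclisation, and termination at C17 leaves the C8=C17 alkene at the one position from which O8 (addition), O7 (allylic oxidation) and O6 (through the C7 ketone) can all be reached.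

## Retrosynthesis

**29 ⇒ 27 + 28 (C13–C14).** The vinyl–alkenyl bond is cut last, so that the acid-labile Z-diene appears only in the final step, under neutral palladium catalysis. The Z geometry is stored in the alkenyl iodide 27 and transferred with retention. Elimination from the native allylic-alcohol side chain would give E/Z and regioisomer mixtures. The forward reaction must couple a free diol monoacetate without base.

**27 ⇒ 26 ⇒ 25 ⇒ 24 (no skeletal bond).** These steps only sort the three ring-B oxygens. O6 is silylated from the moment it is introduced. O8 arrives as an acetate in 24 and is freed to give 25. O7 is acetylated in 26 when it is the only free secondary hydroxyl. The silyl group is removed to give 27 while the robust iodide, not the diene, is present. This order avoids any late differentiation of the C6 and C7 hydroxyls.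

**24 ⇒ 21 + 22 (C12=C13).** An α-iodoethylidene Wittig olefination of aldehyde 21 with the ylide from 22 forms the trisubstituted alkene with iodine cis to C11. The neighbouring option, enol triflation at the C13 ketone stage, was set aside: kinetic enolisation goes to the methyl group, and thermodynamic enolisation gives regio- and E/Z mixtures. Precursor 21 is four carbons shorter and has no alkene geometry to control.

**21 ⇒ 19 ⇒ 17 (C12=C13 of an enol ether; C8–O–C13).** Aldehyde 21 and its O8 acetate are the two halves of the cyclic enol ether 19 after oxidative cleavage. Enol ether 19 forms when the unmasked C13 ketone 18 (from ketal 17) condenses with the 1,5-related C8 hydroxyl. The cleavage excises C13/C16 regiospecifically and leaves them as an acetate on O8, which keeps the tertiary alcohol from closing onto the aldehyde as a lactol. A Baeyer–Villiger excision would need more steps and would leave O8 free.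

**17 ⇒ 16 ⇒ 14 ⇒ 13 (C6–O; C7–H; C17–H).** The C6 oxygen comes from Rubottom oxidation of enol ether 14. This is the only enol that ketone 13 can form, because C8 is quaternary. One hydride treatment of 16 then sets C7 and opens the spiro-epoxide to give 17. Dihydroxylation of a C6=C7 alkene would give a cis diol and epoxide opening a trans-diaxial one. Only ketone enol oxidation followed by axial hydride delivery gives the trans-diequatorial pair.

**13 ⇒ 12 ⇒ 11 ⇒ 10 (C8–O, C7–O).** Both oxygens come from the C8=C17 alkene of 10. Allylic hydroxylation gives 11, hydroxyl-directed epoxidation gives 12, and oxidation gives 13. The directing axial C7 hydroxyl and the shielding C10 methyl act in the same sense, so C8 is set with its oxygen equatorial.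

**10 ⇒ 9 ⇒ 7 ⇒ 6 (C13=C14).** The trisubstituted side-chain alkene would not survive the allylic oxidation or the peracid, so it is removed first. Directed epoxidation of the allylic alcohol 6 gives 7 and spares the exocyclic alkene. Periodate cleavage gives methyl ketone 9, masked as dioxolane 10. The cost is stated openly: C14/C15 and later C13/C16 are discarded and bought back from 22 and 28, in exchange for full control of the 12Z geometry.

**6 ⇒ 5 ⇒ 4 (C4–C5 and C9–C10; key disconnection).** Cutting both ring bonds opens the decalin to the acyclic, achiral diphosphate 4. It removes two rings and three stereocentres at once and explains the position of the C8=C17 alkene. Laboratory polyene cyclisations give racemates or need terminating auxiliaries and rarely stop cleanly at the exocyclic alkene. The forward reaction therefore asks an ent-copalyl diphosphate synthase for the fold, the stop after two rings and the C17 deprotonation. Diphosphate 5 is then hydrolysed to 6.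

**4 ⇒ 2 + 3 ⇒ 1 (C15–O).** The diphosphate is attached by displacement of allylic chloride 2 with salt 3. Chloride 2 comes from commercial alcohol 1 by a chlorination that preserves all alkene geometries.

## Roads not taken

Alternative 1: Diels–Alder of quinone A1 with diene A2, forming ring A.
- Cut: C1–C10 and C4–C5.
- Forward step: 2,6-dimethyl-1,4-benzoquinone A1 and 4-methylpenta-1,3-diene A2 combine under a chiral oxazaborolidinium Lewis acid to give the cis-fused enedione A3.
- Merits: the quaternary C10 is set by a catalyst, and ring B arrives with carbonyls at C6 and C9, the C7=C8 alkene and the C17 methyl. This is more ring-B functionality than the chosen plan has after its key step. The route is purely chemical and either enantiomer is available.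
- Weak points: A2 has a fully substituted diene terminus with a cis methyl group, which disfavours the s-cis conformer and makes the cycloaddition slow. C5 must be epimerised and the C2=C3 alkene hydrogenated. The C9 carbonyl, flanked by the quaternary C10, must be turned into a C9–H carrying a five-carbon chain with control of a fourth skeletal stereocentre. C8 still needs hydration with the correct sense.
- Comparison: A3 is better for early C6 oxygenation and for scale in ordinary glassware. The chosen plan sets against this that C5, C9 and C10 and the C9 chain position come from one step with no stereochemical repair, and that every later stereocentre is set by the rigid ent-decalin.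

Alternative 2: Diels–Alder of silyloxydiene A4 with alkynoyl pyrazole A5, forming ring B.
- Cut: C7–C8 and C9–C10.
- Forward step: the ring A silyloxydiene A4 adds to 1-(but-2-ynoyl)-3,5-dimethylpyrazole A5 to give diene A6. The catalyst is Cu(NTf2)2 A7, a divalent copper salt, with a chiral bis(oxazoline) ligand.
- Merits: convergent; C10 is set catalytically; the C6 oxygen (silyl enol ether), the C17 methyl and C11 (acyl carbon) are installed together.
- Weak points: the terminus of A4 that becomes C10 is tetrasubstituted and twisted out of conjugation by its neighbours, so reactivity is doubtful. In A6 both C5 and C9 are sp2 and must be reduced with control (trans fusion, C9–H anti to C20), one of them on a tetrasubstituted alkene. C7 carries no oxygen. The chain must be grown from a single carbon.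
- Comparison: A6 is as good as the chosen plan at C6 and needs no protein. It leaves two of the three skeletal stereocentres open, where the chosen key step closes all three.

Alternative 3: auxiliary-controlled intramolecular Diels–Alder of triene A8, forming rings A and B.
- Cut: C5–C10 and C8–C9.
- Forward step: triene A8 cyclises to the trans-fused adduct A9 under Me2AlCl A10.
- Merits: this is the closest chemical rival in bond economy. Two rings and four stereocentres (C5, C8, C9, C10) form in one step, the fusion is trans directly, and C7 is oxygenated.
- Weak points: the dienophile carbon of A8 that becomes C10 is fully substituted and the diene terminus is neopentyl (next to C4), a demanding transition state. A8 needs a long linear synthesis with two defined alkene geometries. C8 arrives in A9 as CH(CH3), so the C7 ketone must later be enolised towards C8 and towards C6 in separate, regiocontrolled oxidations. The imide carbon must be homologated by four carbons.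
- Comparison: A9 is better in that C7 is already oxygenated and no enzyme is needed. The chosen plan sets against this a two-step substrate synthesis and a C8 oxygen that comes directly from the alkene left by the cyclisation.

Key step: step 3

Assumption: the recombinant ent-copalyl diphosphate synthase (for example the Arabidopsis thaliana enzyme expressed in Escherichia coli) is a catalyst prepared in-house; diphosphates 4 and 5 are handled as ammonium salts and drawn as free acids.

## Route

Step 1
Reactants: 1 geranylgeraniol
Product: 2 geranylgeranyl chloride
Conditions: NCS, Me2S, CH2Cl2, −30 → 0 °C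
Reagents that add atoms: N-chlorosuccinimide, ClN1C(=O)CCC1=O
Why: Corey–Kim chlorination; chloride displaces the alkoxysulfonium group at the primary carbon without allylic transposition or E/Z scrambling, which acidic halogenating agents would cause.

Step 2
Reactants: 2 geranylgeranyl chloride; 3 tris(tetrabutylammonium) hydrogen diphosphate
Product: 4 geranylgeranyl diphosphate
Conditions: MeCN, rt; Dowex 50W (NH4+ form); cellulose chromatography (i-PrOH/aq. NH4HCO3)
Reagents that add atoms: none
Why: SN2 displacement of a primary allylic chloride by the organic-soluble diphosphate salt, a standard preparation of prenyl diphosphates; the product is isolated as its ammonium salt.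

Step 3
Reactants: 4 geranylgeranyl diphosphate
Product: 5 ent-copalyl diphosphate
Conditions: recombinant ent-copalyl diphosphate synthase, HEPES buffer pH 7.5, MgCl2 (0.1 mM), DTT, 10% glycerol, 30 °C, substrate fed in portions
Reagents that add atoms: none
Why: The aspartate-rich general acid of the enzyme protonates C3 of the terminal alkene of 4; the tertiary C4 cation is captured by C5 of the C5=C10 alkene (ring A, 6-endo-trig, chair) and the new C10 cation by C9 of the C8=C9 alkene (ring B, 6-endo-trig, chair), and the C8 cation then loses a C17 proton to give the 8(17)-alkene while the allylic diphosphate is never ionised. This is the native reaction of class 2 diterpene cyclases, the enzymatic form of the Stork–Eschenmoser cation–olefin polycyclisation; Brønsted acid-initiated polyene cyclisation is the closest laboratory reaction type. The relative configuration follows from anti addition across the two E alkenes through chair transition states: C5–H and C9–H both end trans to the C10 methyl, which gives the trans ring fusion and an equatorial side chain. The absolute configuration at C5, C9 and C10 (all R) is set by the enzyme, which binds the chain in the antipodal chair–chair fold; the achiral substrate has no bias of its own. The step needs three selectivities that 4 cannot supply: the ent fold, a stop after two rings without attack by the C13=C14 alkene or capture by water, and deprotonation at C17 and not at C7 or C9; all are imposed by the active-site contour and the position of the catalytic base. Inhibition by the complex of 4 with divalent magnesium is countered by a low MgCl2 concentration and portionwise feeding.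

Step 4
Reactants: 5 ent-copalyl diphosphate
Product: 6 ent-copalol
Conditions: calf intestinal alkaline phosphatase, glycine buffer pH 9, MgCl2, 37 °C; extraction into hexane
Reagents that add atoms: none
Why: Enzymatic phosphate ester hydrolysis proceeds by P–O cleavage, so the allylic C–O bond and the 13E alkene are untouched; acid hydrolysis would ionise the allylic diphosphate.

Step 5
Reactants: 6 ent-copalol
Product: 7 13,14-epoxy-ent-labd-8(17)-en-15-ol
Conditions: VO(acac)2 (cat.), t-BuOOH, CH2Cl2, 0 °C → rt
Reagents that add atoms: tert-butyl hydroperoxide, CC(C)(C)OO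
Why: Hydroxyl-directed vanadium-catalysed epoxidation reaches only the allylic-alcohol alkene and leaves the isolated 8(17)-methylene; the configuration of the two epoxide carbons is irrelevant because both are destroyed in step 6.

Step 6
Reactants: 7 13,14-epoxy-ent-labd-8(17)-en-15-ol
Product: 9 14,15-dinor-ent-labd-8(17)-en-13-one, via triol 8 (not isolated)
Conditions: H5IO6, THF/H2O, 0 °C → rt
Reagents that add atoms: water, O
Why: Periodic acid hydrolyses the epoxide and cleaves the resulting 13,14,15-triol (Malaprade glycol cleavage) to the C13 methyl ketone; the 1,1-disubstituted alkene does not react with periodate.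

Step 7
Reactants: 9 14,15-dinor-ent-labd-8(17)-en-13-one
Product: 10 ethylene ketal of 9
Conditions: TMSOCH2CH2OTMS, TMSOTf (cat.), CH2Cl2, −78 → −20 °C; pyridine quench
Reagents that add atoms: 1,2-bis(trimethylsilyloxy)ethane, C[Si](C)(C)OCCO[Si](C)(C)C
Why: Noyori acetalisation masks the only ketone under aprotic, cold conditions, without the protic acid and heat that would move the exocyclic alkene into the ring; the later base, enol-silylation and hydride steps must address C7 only.

Step 8
Reactants: 10 ethylene ketal of 9
Product: 11 7-hydroxy-8(17)-ene ketal (C7–OH axial)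
Conditions: SeO2 (cat.), t-BuOOH, CH2Cl2, 0 °C → rt
Reagents that add atoms: selenium dioxide (oxygen carrier), O=[Se]=O; tert-butyl hydroperoxide (terminal oxidant), CC(C)(C)OO
Why: Riley allylic hydroxylation (ene reaction, then [2,3]-shift) attacks the ring methylene C7 in preference to the hindered methine C9 and returns the double bond to C8=C17, delivering oxygen axially on the face away from the C10 methyl. The C7 carbinol is oxidised in step 10, but its axial orientation is what directs step 9.

Step 9
Reactants: 11 7-hydroxy-8(17)-ene ketal
Product: 12 7-hydroxy-8,17-epoxide ketal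
Conditions: VO(acac)2 (cat.), t-BuOOH, CH2Cl2, rt
Reagents that add atoms: tert-butyl hydroperoxide, CC(C)(C)OO
Why: Hydroxyl-directed epoxidation: the axial C7 hydroxyl and the axial C10 methyl, which shields the other face, both send oxygen to the face opposite C20. The new C8–O bond is therefore equatorial and C17 axial, which is the C8 configuration of the target.

Step 10
Reactants: 12 7-hydroxy-8,17-epoxide ketal
Product: 13 7-oxo-8,17-epoxide ketal
Conditions: Dess–Martin periodinane, NaHCO3, CH2Cl2, 0 °C → rt
Reagents that add atoms: none
Why: Dess–Martin oxidation of the secondary epoxy alcohol under buffered conditions gives the α,β-epoxy ketone without opening the spiro-epoxide or the acetal.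

Step 11
Reactants: 13 7-oxo-8,17-epoxide ketal
Product: 14 C6=C7 silyl enol ether
Conditions: LiN(SiMe3)2, THF, −78 °C; TBSOTf, −78 °C; Et3N quench
Reagents that add atoms: tert-butyldimethylsilyl trifluoromethanesulfonate, CC(C)(C)[Si](C)(C)OS(=O)(=O)C(F)(F)F
Why: C8 is quaternary, so the C7 ketone can enolise only towards C6; O-silylation of the lithium enolate at −78 °C is much faster than attack of the silyl triflate on the deactivated α-keto epoxide.

Step 12
Reactants: 14 C6=C7 silyl enol ether
Product: 16 6-silyloxy-7-oxo-8,17-epoxide ketal, via silyloxy epoxide 15 (not isolated)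
Conditions: mCPBA, NaHCO3, CH2Cl2, −20 → 0 °C, then rt
Reagents that add atoms: 3-chloroperoxybenzoic acid, OOC(=O)c1cccc(Cl)c1
Why: Rubottom oxidation: the electron-rich enol ether is epoxidised on the face opposite the two syn-axial methyl groups (on C10 and C4), and the silyloxy epoxide opens with 1,4-silyl shift. The new C6 oxygen is therefore equatorial and already protected.

Step 13
Reactants: 16 6-silyloxy-7-oxo-8,17-epoxide ketal
Product: 17 6-silyloxy-7,8-diol ketal
Conditions: LiAlH4, THF, −78 → 0 °C, then rt; Fieser work-up
Reagents that add atoms: none
Why: The small hydride adds axially to C7 from the face that carries only the axial hydrogens of C5 and C9 (the other face is blocked by the axial C17 methylene), giving the equatorial C7 alcohol. It then opens the spiro-epoxide at the primary C17, leaving the equatorial tertiary C8 alcohol with its axial methyl as set in step 9.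

Step 14
Reactants: 17 6-silyloxy-7,8-diol ketal
Product: 19 cyclic enol ether, via hydroxy ketone 18 (not isolated)
Conditions: PPTS, acetone/H2O (10:1), 50 °C; then PPTS (cat.), toluene, 4 Å MS, 70 °C
Reagents that add atoms: none
Why: Acetal hydrolysis frees the C13 ketone, and the 1,5-related tertiary C8 hydroxyl closes to the hemiketal and dehydrates to the more stable endocyclic enol ether (cyclodehydration of the sclareol oxide type). The free C7 hydroxyl cannot bridge to C13 as a bicyclic ketal, because that bridge would have to stand axial on a pyran ring that is trans-fused to ring B. The mild acid spares the hindered silyl ether, and the ring marks C12=C13 for regiospecific cleavage.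

Step 15
Reactants: 19 cyclic enol ether
Product: 21 8-acetoxy-12-aldehyde, via methoxy hydroperoxide 20 (not isolated)
Conditions: O3, CH2Cl2/MeOH (4:1), NaHCO3, −78 °C; Me2S, −78 °C → rt
Reagents that add atoms: ozone, [O-][O+]=O
Why: Ozonolysis of the enol ether turns the oxygen-bearing carbon directly into the ester and C12 into the aldehyde after reduction of the methoxy hydroperoxide. C13 and C16 leave the skeleton as the O8 acetate, which prevents lactol formation with the new aldehyde.

Step 16
Reactants: 21 8-acetoxy-12-aldehyde; 22 ethyltriphenylphosphonium iodide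
Product: 24 (12Z)-13-iodoalkene 8-acetate, via (1-iodoethyl)triphenylphosphonium iodide 23 (not isolated)
Conditions: 22, n-BuLi, THF, 0 °C → rt; I2, −78 °C; NaN(SiMe3)2, −78 → −20 °C; then 21, −78 → −20 °C
Reagents that add atoms: iodine, II
Why: Stork–Zhao α-iodoalkylidene Wittig olefination: the non-stabilised iodo-ylide adds to the unhindered aldehyde under kinetic control and gives the Z-2-iodoalk-2-ene with iodine cis to C11, which fixes the C12=C13 geometry. The ylide is too weak a base to deprotonate the free C7 hydroxyl.

Step 17
Reactants: 24 (12Z)-13-iodoalkene 8-acetate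
Product: 25 (12Z)-13-iodoalkene 7,8-diol
Conditions: i-Bu2AlH, CH2Cl2, −78 → 0 °C; aq. potassium sodium tartrate
Reagents that add atoms: none
Why: Reductive ester cleavage frees the tertiary O8 without alkoxide-mediated acyl shifts; the alkenyl iodide and the silyl ether are inert at low temperature. Any material whose acetyl group has already moved to O7 converges on the same diol.

Step 18
Reactants: 25 (12Z)-13-iodoalkene 7,8-diol
Product: 26 (12Z)-13-iodoalkene 7-acetate
Conditions: Ac2O, pyridine, DMAP (cat.), CH2Cl2, 0 °C → rt
Reagents that add atoms: acetic anhydride, CC(=O)OC(C)=O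
Why: Nucleophile-catalysed acylation: of the two free hydroxyls only the secondary one at C7 reacts under these conditions, since the tertiary C8 alcohol needs forcing conditions; O6 is still silylated, so the acetate can go only to O7.

Step 19
Reactants: 26 (12Z)-13-iodoalkene 7-acetate
Product: 27 (12Z)-13-iodoalkene 6,8-diol 7-acetate
Conditions: aq. HF (48%), MeCN, 0 °C → rt
Reagents that add atoms: none
Why: Acidic fluoride cleaves the hindered silyl ether; the 1,2-acyl shift of the C7 acetate to O6, which an alkoxide would trigger, is slow in acid, and the alkenyl iodide tolerates the acid where the final diene would not.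

Step 20
Reactants: 27 (12Z)-13-iodoalkene 6,8-diol 7-acetate; 28 tributyl(vinyl)stannane
Product: 29 target compound
Conditions: Pd2(dba)3 (cat.), AsPh3, NMP, rt → 40 °C; KF work-up; Et3N-deactivated silica
Reagents that add atoms: none
Why: Stille coupling: oxidative addition of zerovalent palladium into the alkenyl carbon–iodine bond, transmetalation with the vinylstannane and reductive elimination all go with retention, so the Z iodide gives the 12Z diene. The neutral, base-free conditions leave the free hydroxyls, the acetate and the acid-labile diene untouched.

## Compound list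

1 | geranylgeraniol, (2E,6E,10E)-3,7,11,15-tetramethylhexadeca-2,6,10,14-tetraen-1-ol | CC(C)=CCC/C(C)=C/CC/C(C)=C/CC/C(C)=C/CO | starting material
2 | (2E,6E,10E)-geranylgeranyl chloride | CC(C)=CCC/C(C)=C/CC/C(C)=C/CC/C(C)=C/CCl | intermediate
3 | tris(tetrabutylammonium) hydrogen diphosphate | CCCC[N+](CCCC)(CCCC)CCCC.CCCC[N+](CCCC)(CCCC)CCCC.CCCC[N+](CCCC)(CCCC)CCCC.OP(=O)([O-])OP(=O)([O-])[O-] | starting material
4 | (2E,6E,10E)-geranylgeranyl diphosphate (ammonium salt, drawn as free acid) | CC(C)=CCC/C(C)=C/CC/C(C)=C/CC/C(C)=C/COP(=O)(O)OP(=O)(O)O | intermediate
5 | ent-copalyl diphosphate, ent-labda-8(17),13E-dien-15-yl diphosphate, 5R,9R,10R (ammonium salt, drawn as free acid) | OP(O)(=O)OP(=O)(O)OC/C=C(\C)CC[C@@H]1C(=C)CC[C@@H]2C(C)(C)CCC[C@]21C | intermediate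
6 | ent-copalol, ent-labda-8(17),13E-dien-15-ol | OC/C=C(\C)CC[C@@H]1C(=C)CC[C@@H]2C(C)(C)CCC[C@]21C | intermediate
7 | 13,14-epoxy-ent-labd-8(17)-en-15-ol (trans-epoxide, both diastereomers at C13/C14) | OCC3OC3(C)CC[C@@H]1C(=C)CC[C@@H]2C(C)(C)CCC[C@]21C | intermediate
8 | ent-labd-8(17)-ene-13,14,15-triol (diastereomers at C13/C14) | OCC(O)C(C)(O)CC[C@@H]1C(=C)CC[C@@H]2C(C)(C)CCC[C@]21C | intermediate (not isolated)
9 | 14,15-dinor-ent-labd-8(17)-en-13-one | CC(=O)CC[C@@H]1C(=C)CC[C@@H]2C(C)(C)CCC[C@]21C | intermediate
10 | ethylene ketal of 9 (C13 as 2-methyl-1,3-dioxolane) | CC3(OCCO3)CC[C@@H]1C(=C)CC[C@@H]2C(C)(C)CCC[C@]21C | intermediate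
11 | 7-hydroxy derivative of 10; C7–OH axial, on the face opposite the C10 methyl | CC3(OCCO3)CC[C@@H]1C(=C)[C@@H](O)C[C@@H]2C(C)(C)CCC[C@]21C | intermediate
12 | 8,17-epoxide of 11; epoxide oxygen equatorial on C8 (face opposite the C10 methyl), C17 axial | CC3(OCCO3)CC[C@@H]1[C@]4(CO4)[C@@H](O)C[C@@H]2C(C)(C)CCC[C@]21C | intermediate
13 | 7-oxo-8,17-epoxide ketal (α,β-epoxy ketone) | CC3(OCCO3)CC[C@@H]1[C@]4(CO4)C(=O)C[C@@H]2C(C)(C)CCC[C@]21C | intermediate
14 | C6=C7 tert-butyldimethylsilyl enol ether of 13 | CC3(OCCO3)CC[C@@H]1[C@]4(CO4)C(O[Si](C)(C)C(C)(C)C)=C[C@@H]2C(C)(C)CCC[C@]21C | intermediate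
15 | 6,7-epoxide of 14 (oxygen on the face opposite the C10 methyl) | CC3(OCCO3)CC[C@@H]1[C@]4(CO4)[C@@]5(O[Si](C)(C)C(C)(C)C)O[C@H]5[C@@H]2C(C)(C)CCC[C@]21C | intermediate (not isolated)
16 | 6-(tert-butyldimethylsilyloxy)-7-oxo-8,17-epoxide ketal; C6–O equatorial, opposite the C10 methyl | CC3(OCCO3)CC[C@@H]1[C@]4(CO4)C(=O)[C@@H](O[Si](C)(C)C(C)(C)C)[C@@H]2C(C)(C)CCC[C@]21C | intermediate
17 | 6-silyloxy-7,8-diol ketal; C7–OH equatorial (same face as the C10 methyl), C8–OH equatorial (opposite face), C8–CH3 axial | CC3(OCCO3)CC[C@@H]1[C@@](C)(O)[C@H](O)[C@@H](O[Si](C)(C)C(C)(C)C)[C@@H]2C(C)(C)CCC[C@]21C | intermediate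
18 | 6-silyloxy-7,8-dihydroxy-14,15-dinor-ent-labdan-13-one | CC(=O)CC[C@@H]1[C@@](C)(O)[C@H](O)[C@@H](O[Si](C)(C)C(C)(C)C)[C@@H]2C(C)(C)CCC[C@]21C | intermediate (not isolated)
19 | cyclic enol ether, 8,13-epoxy-14,15-dinor-ent-labd-12-ene carrying 6-OTBS and 7-OH | CC3=CC[C@@H]1[C@@](C)(O3)[C@H](O)[C@@H](O[Si](C)(C)C(C)(C)C)[C@@H]2C(C)(C)CCC[C@]21C | intermediate
20 | 12-hydroperoxy-12-methoxy-13,14,15,16-tetranor-ent-labdane, 8-acetate, 7-OH, 6-OTBS (C12 epimers) | COC(OO)C[C@@H]1[C@@](C)(OC(C)=O)[C@H](O)[C@@H](O[Si](C)(C)C(C)(C)C)[C@@H]2C(C)(C)CCC[C@]21C | intermediate (not isolated)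
21 | 8-acetoxy-7-hydroxy-6-(tert-butyldimethylsilyloxy)-13,14,15,16-tetranor-ent-labdan-12-al | O=CC[C@@H]1[C@@](C)(OC(C)=O)[C@H](O)[C@@H](O[Si](C)(C)C(C)(C)C)[C@@H]2C(C)(C)CCC[C@]21C | intermediate
22 | ethyltriphenylphosphonium iodide | CC[P+](c1ccccc1)(c1ccccc1)c1ccccc1.[I-] | starting material
23 | (1-iodoethyl)triphenylphosphonium iodide | CC(I)[P+](c1ccccc1)(c1ccccc1)c1ccccc1.[I-] | intermediate (not isolated)
24 | (12Z)-13-iodo-14,15-dinor-ent-labd-12-ene, 8-acetate, 7-OH, 6-OTBS | C/C(I)=C/C[C@@H]1[C@@](C)(OC(C)=O)[C@H](O)[C@@H](O[Si](C)(C)C(C)(C)C)[C@@H]2C(C)(C)CCC[C@]21C | intermediate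
25 | (12Z)-13-iodo-14,15-dinor-ent-labd-12-ene-7,8-diol, 6-OTBS | C/C(I)=C/C[C@@H]1[C@@](C)(O)[C@H](O)[C@@H](O[Si](C)(C)C(C)(C)C)[C@@H]2C(C)(C)CCC[C@]21C | intermediate
26 | (12Z)-13-iodo-14,15-dinor-ent-labd-12-ene, 7-acetate, 8-OH, 6-OTBS | C/C(I)=C/C[C@@H]1[C@@](C)(O)[C@H](OC(C)=O)[C@@H](O[Si](C)(C)C(C)(C)C)[C@@H]2C(C)(C)CCC[C@]21C | intermediate
27 | (12Z)-13-iodo-14,15-dinor-ent-labd-12-ene-6,8-diol 7-acetate | C/C(I)=C/C[C@@H]1[C@@](C)(O)[C@H](OC(C)=O)[C@@H](O)[C@@H]2C(C)(C)CCC[C@]21C | intermediate
28 | tributyl(vinyl)stannane | C=C[Sn](CCCC)(CCCC)CCCC | starting material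
29 | (12Z)-6,8-dihydroxy-ent-labda-12,14-dien-7-yl acetate; 6-OH and 8-OH on the face opposite the C10 methyl, 7-OAc and C8–CH3 on the same face as the C10 methyl | C=C/C(C)=C\C[C@@H]1[C@@](C)(O)[C@H](OC(C)=O)[C@@H](O)[C@@H]2C(C)(C)CCC[C@]21C | target

## Step count and least certain steps

Total: 20 steps. Longest linear sequence: 20 steps (1 → 29); 3, 22 and 28 enter along this line.

**Step 3 (key step).** The most likely failure is throughput, not selectivity: the cyclase is inhibited by its substrate–magnesium complex and by accumulating product, and diphosphate 4 slowly hydrolyses in buffer, so gram amounts of 5 may be out of reach in vitro. The fallback moves the same cyclisation into a cell. An Escherichia coli strain carrying a heterologous mevalonate pathway and a geranylgeranyl diphosphate synthase makes 4 from glucose at a low steady-state concentration. The co-expressed cyclase converts it to 5, and endogenous phosphatases release the alcohol into a dodecane overlay. This path sets out at the level of 4 (made in the cell, so that 1–3 are not needed) and comes back to the route at 6; it makes no new compound.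

**Step 12 (with the enolisation of step 11).** Deprotonation of the hindered C6 position may be slow. The acid co-product may open the silyloxy epoxide or the neighbouring spiro-epoxide before the silyl shift, or the silyl group may be lost, which allows α-ketol transposition. The fallback sets out from 13 and comes back at 16. The potassium enolate of 13 (KN(SiMe3)2, THF, −78 °C) is oxidised directly with 2-(phenylsulfonyl)-3-phenyloxaziridine (Davis hydroxylation) and quenched cold, giving the 6-hydroxy-7-oxo-8,17-epoxide ketal F1. Silylation of F1 with TBSOTf and 2,6-lutidine at −78 °C then gives 16. Oxygen transfer to the enolate replaces enol-ether epoxidation and rearrangement, and protection becomes a separate operation.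

**Step 13.** In the aprotic medium the silyl group may migrate from O6 to the new C7 alkoxide, and the bulky neighbours may erode the preference for axial attack. The fallback sets out from 16 and comes back at 17 and splits the reduction into two chemoselective operations. Luche reduction (NaBH4, CeCl3·7H2O, MeOH, −40 °C) protonates the alkoxide as it forms, which removes the driving force for silyl migration, and gives the epoxy alcohol F2. Opening of F2 with LiBHEt3 in THF at 0 °C, at the primary C17, then gives 17.

**Step 16.** The iodo-ylide decomposes above about −20 °C, so conversion and Z selectivity may be moderate. A base-induced acetyl shift from O8 to O7 in 21 would free the C8 alkoxide, which would close onto the aldehyde as a lactol and stall the olefination. The fallback sets out from 21 and comes back at 29, and it builds the diene by carbonyl olefinations only, without iodine, tin or palladium. Still–Gennari olefination of 21 with ethyl 2-[bis(2,2,2-trifluoroethoxy)phosphoryl]propanoate (KN(SiMe3)2, 18-crown-6, THF, −78 °C) should give the Z-enoate F3. i-Bu2AlH then reduces the ester and removes the tertiary acetate, giving the Z-allylic alcohol F4, and MnO2 oxidises only the allylic primary alcohol to the Z-enal F5, which is kept cold and used at once. Salt-free Ph3P=CH2 at −78 °C gives the diene diol F6, acetylation (Ac2O, pyridine, DMAP) gives the silyl-protected diene acetate F7, and HF·pyridine buffered with pyridine gives 29. The cost is one more step and a final desilylation in the presence of the diene.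

## Further compounds

F0 | step 3 | none | none
F1 | step 12 | 6-hydroxy-7-oxo-8,17-epoxide ketal (C6–OH equatorial, opposite the C10 methyl) | CC3(OCCO3)CC[C@@H]1[C@]4(CO4)C(=O)[C@@H](O)[C@@H]2C(C)(C)CCC[C@]21C
F2 | step 13 | 6-silyloxy-7-hydroxy-8,17-epoxide ketal (C7–OH equatorial, same face as the C10 methyl) | CC3(OCCO3)CC[C@@H]1[C@]4(CO4)[C@H](O)[C@@H](O[Si](C)(C)C(C)(C)C)[C@@H]2C(C)(C)CCC[C@]21C
F3 | step 16 | ethyl (12Z)-8-acetoxy-7-hydroxy-6-silyloxy-15-nor-ent-labd-12-en-14-oate (Z-enoate) | CCOC(=O)/C(C)=C\C[C@@H]1[C@@](C)(OC(C)=O)[C@H](O)[C@@H](O[Si](C)(C)C(C)(C)C)[C@@H]2C(C)(C)CCC[C@]21C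
F4 | step 16 | (12Z)-6-silyloxy-15-nor-ent-labd-12-ene-7,8,14-triol | OC/C(C)=C\C[C@@H]1[C@@](C)(O)[C@H](O)[C@@H](O[Si](C)(C)C(C)(C)C)[C@@H]2C(C)(C)CCC[C@]21C
F5 | step 16 | (12Z)-7,8-dihydroxy-6-silyloxy-15-nor-ent-labd-12-en-14-al | O=C/C(C)=C\C[C@@H]1[C@@](C)(O)[C@H](O)[C@@H](O[Si](C)(C)C(C)(C)C)[C@@H]2C(C)(C)CCC[C@]21C
F6 | step 16 | (12Z)-6-silyloxy-ent-labda-12,14-diene-7,8-diol | C=C/C(C)=C\C[C@@H]1[C@@](C)(O)[C@H](O)[C@@H](O[Si](C)(C)C(C)(C)C)[C@@H]2C(C)(C)CCC[C@]21C
F7 | step 16 | (12Z)-8-hydroxy-6-silyloxy-ent-labda-12,14-dien-7-yl acetate | C=C/C(C)=C\C[C@@H]1[C@@](C)(O)[C@H](OC(C)=O)[C@@H](O[Si](C)(C)C(C)(C)C)[C@@H]2C(C)(C)CCC[C@]21C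
A1 | alternative 1 | 2,6-dimethyl-1,4-benzoquinone | CC1=CC(=O)C=C(C)C1=O
A2 | alternative 1 | 4-methylpenta-1,3-diene | CC(C)=CC=C
A3 | alternative 1 | cis-fused ring A cyclohexene–ring B enedione adduct | O=C1C(C)=CC(=O)[C@H]2C(C)(C)C=CC[C@]21C
A4 | alternative 2 | 1-[1-(tert-butyldimethylsilyloxy)ethenyl]-2,6,6-trimethylcyclohex-1-ene | C=C(O[Si](C)(C)C(C)(C)C)C1=C(C)CCCC1(C)C
A5 | alternative 2 | 1-(but-2-ynoyl)-3,5-dimethylpyrazole | CC#CC(=O)n1nc(C)cc1C
A6 | alternative 2 | bicyclic 5,8-diene with C6 silyl enol ether and C9 acyl pyrazole | Cc1cc(C)n(n1)C(=O)C1=C(C)CC(O[Si](C)(C)C(C)(C)C)=C2C(C)(C)CCC[C@]21C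
A7 | alternative 2 | copper bis(trifluoromethanesulfonyl)imide, Cu(NTf2)2 | [Cu+2].[N-](S(=O)(=O)C(F)(F)F)S(=O)(=O)C(F)(F)F.[N-](S(=O)(=O)C(F)(F)F)S(=O)(=O)C(F)(F)F
A8 | alternative 3 | E-enimide triene with (E,Z)-2-silyloxydiene and (R)-4-benzyloxazolidinone auxiliary | O=C(/C=C(\C)CCCC(C)(C)/C=C/C(O[Si](C)(C)C(C)(C)C)=C/C)N1C(=O)OC[C@H]1Cc1ccccc1
A9 | alternative 3 | trans-fused bicyclic C6=C7 silyl enol ether bearing the C9 imide | O=C(N1C(=O)OC[C@H]1Cc1ccccc1)[C@@H]1[C@H](C)C(O[Si](C)(C)C(C)(C)C)=C[C@@H]2C(C)(C)CCC[C@]21C
A10 | alternative 3 | dimethylaluminium chloride, Me2AlCl | C[Al](C)Cl
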